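| flask | D | Z | Q | temperature | remark | time |
|---|---|---|---|---|---|---|
| eta | 20 mM | 14 mM | 10 mM | 10 °C | run made earlier |  |
| theta | 20 mM | 14 mM | 40 mM | 40 °C | run made earlier |  |
| delta | 10 mM | 14 mM | 20 mM | 10 °C | run made earlier |  |
| Monday's | 20 mM | 14.0 mM | 20.0 mM | 65 °C |  | 8.0 min |
| Thursday's | 20 mM | 14.0 mM | 20.0 mM | 40 °C |  | 8.0 min |
| Tuesday's | 20 mM | 14.0 mM | 20.0 mM | 15 °C |  | 8.0 min |

- eta (time / min: E / %, G / %): 10.0: 5.7, 10.0; 20.0: 10.6, 15.8; 40.0: 16.9, 21.7; 60.0: 22.0, 26.6; 120: 29.8, 31.1
- theta (time / min: E / %, G / %): 5.00: 13.9, 73.6; 10.0: 14.6, 81.9; 15.0: 15.0, 83.9; 20.0: 15.6, 84.7; 30.0: 15.2, 84.1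
- delta (time / min: E / %, G / %): 10.0: 5.9, 19.4; 30.0: 11.7, 41.2; 60.0: 17.7, 56.3; 90.0: 19.3, 63.5; 120: 21.7, 67.9

(scatter of a reading: 0.5 percentage points)

- the flask with the highest share of E in all that became E or G ("all alike" if they lie within 1.5 percentage points) (Monday's / Thursday's / Tuesday's / all alike)
- share of E in all that became E or G, Monday's
- share of E in all that became E or G, Thursday's
- share of E in all that became E or G, Tuesday's

- what is said of E includes L
- the numbers in the tables scatter by 0.5 percentage points (one standard deviation)
- on the list of suspects stand: D + Z -> E; Q + Z -> J; D + Q -> G; Q + E <-> L; Z -> X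

To whoever takes the bench: each D that reacts goes with Z to E or with Q to G, and both paths need D, so the amount of D drops out of their ratio and, at one temperature, the share of fresh product that is E depends on Z against Q. In the delta run at 10.0 min, G over E, times Z over Q, reads 2.30. This is how strongly D favours Q over Z at equal amounts, a selectivity factor. The eta run reads 2.46, within the scatter of such a ratio. The starting share of E is one over one plus the factor times Q over Z, which for these charges, with the factor as read at 10 °C, gives 23.3%.

I expect Tuesday's, being cold, to stay near that at 8.0 min. The warm flasks need care: in the theta run E stays near 15.2% from 10.0 min on, while G climbs from 81.9% to 84.1%. Monday's is hotter than theta, so I expect E to stall there too and its share to be held down, though theta also differs from Monday's in its Q. Don't add Q: at theta's charge the same factor gives a starting share of 13.2%.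

The forecast says 32%, 29% and 24% for Monday's, Thursday's and Tuesday's, because when warm Q “falls faster relative to Z”. The flasks give 19.5%, 28.8% and 24.9%, so Thursday's stands highest.

    D + Z → E (k = 0.130 /M/s, Ea = 68.0 kJ/mol)
    Q + Z → J (k = 0.0450 /M/s, Ea = 62.0 kJ/mol)
    D + Q → G (k = 0.220 /M/s, Ea = 59.0 kJ/mol)
    Q + E ⇌ L, settled at all times (K = 110 /M, ΔH = −25.0 kJ/mol)
    Z → X (k = 0.00170 /s, Ea = 97.0 kJ/mol)
    (constants at 40 °C)

Just after the start of Tuesday's, D goes to G 3.3 times as fast as to E, which makes the starting share 23.5% against my 23.3%. The neighbouring flask is Tuesday's with 56 mM of Z. The same factor gives it a starting share of 54.9%. At 8.00 min that flask gave a share of 60.0%, with 25.3% of the D charged as E, L counted, and 16.9% as G.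

All runs were generated by integration from invented constants; noise was put on by code.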